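**Retrosynthetic overview**

1. C7–OH is traced back to the C8=C17 exocyclic methylene of ring B (SeO2 ene/[2,3] oxidation at the end). That alkene, with C7 as its allylic CH2 two atoms from C6, is the footprint of a C9 isopropenyl group, so ring B is opened at C6–C7 to a ring-A aldehyde (C6 raised to the aldehyde level, its oxygen removed again after the closure).
2. The C9–C10 bond and the vicinal tertiary/quaternary pair come from a Johnson–Claisen rearrangement through a ketene acetal whose geometry is locked in a temporary γ-lactone ring (C20 carbonyl, C6 oxygen) fused cis to ring A. The allyl partner is (E)-8-hydroxylinalool silyl ether, which brings C7–C9, C11–C17 and the C13 stereocentre.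
3. Ring A, with C5 and the C2=C3 alkene, comes from an auxiliary-controlled Diels–Alder reaction of a fumaroyl imide with 4-methylpenta-1,3-diene; the 2α,3α-diol is set on the convex face of the cis-lactone before any other alkene is present.
4. Order of ring formation: ring A (cycloaddition), temporary lactone ring (opened in step 10), ring B (step 14). End game: C6 deoxygenation, monoangeloylation, allylic hydroxylation at C7, desilylation.

Key step: step 14

Remark: atom numbers and α/β descriptors are those of the labdane skeleton of the target (ring A = C1–C5 and C10, ring B = C5–C10), also for the ring-A and 6,7-seco intermediates; the C6 carbinol of 21 and 22 is drawn as the expected 6β epimer, although either epimer serves.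

**Route**

Step 1
Reactants: 1 (S)-4-benzyl-1,3-oxazolidin-2-one; 2 methyl (E)-4-chloro-4-oxobut-2-enoate
Product: 3 methyl (E)-4-[(4S)-4-benzyl-2-oxo-1,3-oxazolidin-3-yl]-4-oxobut-2-enoate
Conditions: LiCl, Et3N, THF, 0 °C → rt
Reagents that add atoms: none
Why: N-acylation of the oxazolidinone by the acid chloride under LiCl/Et3N activation should give the fumaroyl imide with the (E)-alkene intact.

Step 2
Reactants: 3 fumaroyl imide; 4 4-methylpenta-1,3-diene
Product: 5 methyl (1S,6R)-6-{[(4S)-4-benzyl-2-oxo-1,3-oxazolidin-3-yl]carbonyl}-5,5-dimethylcyclohex-3-ene-1-carboxylate (imide carbon = C6 on C5; ester carbon = C20 on C10; trans)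
Conditions: Et2AlCl (1.4 equiv), CH2Cl2, −78 → −30 °C
Reagents that add atoms: none
Why: Auxiliary-controlled Diels–Alder reaction: Et2AlCl chelates both imide carbonyls, so the CH2 terminus of the diene should bond to the ester-bearing carbon (C10) and the CMe2 terminus to the imide-bearing carbon (C5) on the face opposite the benzyl group, which sets C5, places C10 trans to it and delivers the C2=C3 alkene.

Step 3
Reactants: 5 Diels–Alder adduct
Product: 7 (3aR,7aR)-4,4-dimethyl-3a,4,7,7a-tetrahydro-2-benzofuran-1(3H)-one (cis-fused 20,6-lactone of ring A), via hydroxy ester 6 (not isolated)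
Conditions: NaBH4, THF/H2O, 0 °C → rt; then DBU, toluene, 80 °C
Reagents that add atoms: none
Why: NaBH4 in aqueous THF cleaves the N-acyloxazolidinone reductively to the C6 primary alcohol and spares the methyl ester; DBU then epimerises C10 through the ester/lactone enolate and the hydroxy ester should close to the cis-fused γ-lactone, the thermodynamic isomer on a cyclohexene ring.

Step 4
Reactants: 7 cis-lactone
Product: 8 (3aR,5S,6R,7aR)-5,6-dihydroxy-4,4-dimethylhexahydro-2-benzofuran-1(3H)-one (2α,3α-diol)
Conditions: OsO4 (2 mol %), N-methylmorpholine N-oxide, acetone/H2O, rt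
Reagents that add atoms: N-methylmorpholine N-oxide (C[N+]1([O-])CCOCC1); water (O)
Why: Upjohn dihydroxylation should occur on the convex α face of the cis-fused bicycle, anti to the lactone ring, which sets C2 and C3 relative to C5 while no other alkene is present.

Step 5
Reactants: 8 diol lactone
Product: 9 (3aR,5S,6R,7aR)-5,6-(isopropylidenedioxy)-4,4-dimethylhexahydro-2-benzofuran-1(3H)-one
Conditions: 2,2-dimethoxypropane, PPTS (cat.), acetone, rt
Reagents that add atoms: 2,2-dimethoxypropane (COC(C)(C)OC)
Why: Acid-catalysed transketalisation of a cis-1,2-diol gives the acetonide, which masks both hydroxyls for the oxonium, hydride and Lewis acid steps.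

Step 6
Reactants: 10 (R)-(−)-linalool
Product: 11 (3R)-3-[(tert-butyldimethylsilyl)oxy]-3,7-dimethylocta-1,6-diene
Conditions: TBSOTf, 2,6-lutidine, CH2Cl2, −78 → 0 °C
Reagents that add atoms: tert-butyldimethylsilyl trifluoromethanesulfonate (CC(C)(C)[Si](C)(C)OS(=O)(=O)C(F)(F)F)
Why: The silyl triflate silylates the hindered tertiary allylic alcohol without touching the C13 stereocentre.

Step 7
Reactants: 11 linalool TBS ether
Product: 12 (2E,6R)-6-[(tert-butyldimethylsilyl)oxy]-2,6-dimethylocta-2,7-dien-1-ol
Conditions: SeO2 (0.3 equiv), t-BuOOH, salicylic acid (cat.), CH2Cl2, rt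
Reagents that add atoms: selenium dioxide (O=[Se]=O); tert-butyl hydroperoxide (CC(C)(C)OO)
Why: SeO2-catalysed allylic hydroxylation (ene reaction, then [2,3]-sigmatropic shift) is selective for the (E)-methyl group of the trisubstituted alkene, and the vinyl group has no allylic hydrogen.

Step 8
Reactants: 9 acetonide lactone; 12 allylic alcohol
Product: 14 mixed cyclic orthoester (C20 of 9 bearing OEt and the allyloxy group of 12; both C20 epimers), via O-ethyl lactonium tetrafluoroborate 13 (not isolated)
Conditions: Et3OBF4, CH2Cl2, rt; then 12, Et3N, −40 → 0 °C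
Reagents that add atoms: triethyloxonium tetrafluoroborate (CC[O+](CC)CC.F[B-](F)(F)F)
Why: O-alkylation of the lactone carbonyl gives a dialkoxycarbenium ion that the primary allylic alcohol traps as the orthoester, the standard entry to lactone-derived ketene acetals.

Step 9
Reactants: 14 mixed orthoester
Product: 16 (13R)-13-[(tert-butyldimethylsilyl)oxy]-2α,3α-(isopropylidenedioxy)-6,7-seco-labda-7,14-dien-20,6-olide, via allyl ketene acetal 15 (not isolated)
Conditions: t-BuCO2H (cat.), o-xylene, 140 °C, −EtOH
Reagents that add atoms: none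
Why: Johnson–Claisen rearrangement: loss of ethanol gives ketene acetal 15, whose geometry is fixed by the five-membered ring (ring oxygen cis to C5, allyloxy group cis to C1), and a chair transition state with C11 of the (E)-alkene equatorial should form C9–C10 on the α face (cis-fused lactone, anti to the axial 4β-methyl), setting C10 and C9 as in the target and unveiling the C9 isopropenyl group (C7 = CH2, C17 = CH3).

Step 10
Reactants: 16 α-quaternary lactone
Product: 17 (13R)-13-[(tert-butyldimethylsilyl)oxy]-2α,3α-(isopropylidenedioxy)-6,7-seco-labda-7,14-diene-6,20-diol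
Conditions: LiAlH4, THF, 0 °C → rt
Reagents that add atoms: none
Why: Hydride reduction opens the temporary lactone to the C6 and C20 primary alcohols without touching any stereocentre, alkene or silyl ether.

Step 11
Reactants: 17 diol
Product: 18 6-O-triethylsilyl ether of 17
Conditions: Et3SiCl, imidazole, CH2Cl2, −40 °C
Reagents that add atoms: chlorotriethylsilane (CC[Si](Cl)(CC)CC)
Why: The C6 hydroxyl on a methine carbon should be silylated faster than the neopentyl C20 hydroxyl on the quaternary C10.

Step 12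
Reactants: 18 mono-TES ether
Product: 19 20-acetate of 18
Conditions: Ac2O, DMAP (cat.), pyridine, rt
Reagents that add atoms: acetic anhydride (CC(=O)OC(C)=O)
Why: DMAP-catalysed acetylation of the remaining neopentyl primary alcohol installs the C20 acetate of the target, which is stable to all later steps.

Step 13
Reactants: 19 acetate TES ether
Product: 20 (13R)-20-acetoxy-13-[(tert-butyldimethylsilyl)oxy]-2α,3α-(isopropylidenedioxy)-6,7-seco-labda-7,14-dien-6-al
Conditions: (COCl)2, DMSO, CH2Cl2, −78 → −30 °C; Et3N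
Reagents that add atoms: none
Why: Primary triethylsilyl ethers are cleaved and oxidised directly under Swern conditions while the tertiary TBS ether, acetonide and acetate are inert, and C5, flanked by two quaternary carbons, should not epimerise at low temperature.

Step 14
Reactants: 20 6,7-seco aldehyde
Product: 21 (13R)-20-acetoxy-13-[(tert-butyldimethylsilyl)oxy]-2α,3α-(isopropylidenedioxy)labda-8(17),14-dien-6β-ol
Conditions: Me2AlCl (2.5 equiv), CH2Cl2, −78 → −20 °C
Reagents that add atoms: none
Why: Me2AlCl activates the C6 aldehyde, the terminal CH2 of the C9 isopropenyl group (C7) attacks C6 while a hydrogen of the C17 methyl is passed to oxygen through a bicyclic chair-like transition state, so C6–C7 forms, ring B closes and the C8=C17 exocyclic methylene appears in one operation, made irreversible by loss of methane from the aluminium alkoxide. The closest known reaction type is the Lewis-acid-promoted type 2 intramolecular carbonyl-ene cyclisation of 6-methylhept-6-enals to 3-methylenecyclohexanols. Ring B closes in the six-membered mode, exo to the C6=O bond and endo to the C7=C8 bond, onto a ring A whose C5 and C10 side arms are already trans, so only the trans-decalin can form. The one new stereocentre, C6, is set by the chair transition state, which needs the C6–O bond axial to reach the C17 hydrogen (6β-OH expected); it is temporary and is erased in step 16. The step needs selectivity for the isopropenyl group over the C14=C15 vinyl group and for hydrogen transfer from C17 rather than C9: the vinyl group has no allylic hydrogen and is out of reach, and the C9 hydrogen cannot reach the oxygen in the bicyclic transition state. The C5 stereocentre α to the aldehyde is flanked by two quaternary carbons and should survive the Lewis acid at low temperature.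

Step 15
Reactants: 21 6β-alcohol
Product: 22 6-O-(1H-imidazol-1-ylcarbonothioyl) derivative of 21
Conditions: 1,1′-thiocarbonyldiimidazole, DMAP, toluene, 90 °C
Reagents that add atoms: 1,1′-thiocarbonyldiimidazole (S=C(n1ccnc1)n1ccnc1)
Why: Thioacylation of the hindered secondary alcohol under neutral conditions (first stage of the Barton–McCombie deoxygenation) avoids base-induced acetate migration.

Step 16
Reactants: 22 thiocarbonylimidazolide
Product: 23 (13R)-20-acetoxy-13-[(tert-butyldimethylsilyl)oxy]-2α,3α-(isopropylidenedioxy)labda-8(17),14-diene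
Conditions: Bu3SnH, AIBN (cat.), toluene, 100 °C
Reagents that add atoms: none
Why: Barton–McCombie deoxygenation: the stannyl radical adds to C=S, β-scission gives the secondary C6 radical, and hydrogen abstraction returns C6 to the CH2 level without touching the neighbouring stereocentres or the alkenes.

Step 17
Reactants: 23 deoxygenated acetonide
Product: 24 (13R)-20-acetoxy-13-[(tert-butyldimethylsilyl)oxy]labda-8(17),14-diene-2α,3α-diol
Conditions: AcOH/THF/H2O (3:1:1), 45 °C
Reagents that add atoms: none
Why: Mild aqueous acid hydrolyses the acetonide, while the hindered tertiary TBS ether, the acetate and the exocyclic alkene should survive.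

Step 18
Reactants: 24 diol; 25 angelic acid, (Z)-2-methylbut-2-enoic acid
Product: 27 (13R)-20-acetoxy-2α-angeloyloxy-13-[(tert-butyldimethylsilyl)oxy]labda-8(17),14-dien-3α-ol, via mixed anhydride 26 (not isolated)
Conditions: 25, 2,4,6-Cl3C6H2COCl, Et3N, toluene, rt; then 24, 80 °C
Reagents that add atoms: none
Why: Yamaguchi-type esterification through the mixed anhydride without a nucleophilic catalyst keeps the Z geometry of the angelate, and the equatorial C2 hydroxyl should react in preference to the axial, neopentyl C3 hydroxyl (no C7 hydroxyl is present yet).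

Step 19
Reactants: 27 angelate
Product: 28 (13R)-20-acetoxy-2α-angeloyloxy-13-[(tert-butyldimethylsilyl)oxy]labda-8(17),14-diene-3α,7α-diol
Conditions: SeO2 (0.5 equiv), t-BuOOH, CH2Cl2, 0 °C → rt
Reagents that add atoms: selenium dioxide (O=[Se]=O); tert-butyl hydroperoxide (CC(C)(C)OO)
Why: SeO2 allylic hydroxylation: ene reaction at C17 with removal of the axial 7α-hydrogen, then [2,3]-sigmatropic shift, should return the C8=C17 alkene and deliver oxygen to the α face of C7 (axial alcohol), as is typical of exocyclic methylene cyclohexanes; the vinyl group has no allylic hydrogen and the angelate alkene is electron-poor.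

Step 20
Reactants: 28 silyl ether
Product: 29 (13R)-20-acetoxy-2α-angeloyloxylabda-8(17),14-diene-3α,7α,13-triol (CNP0251485.1)
Conditions: HF·pyridine, pyridine, THF, 0 °C → rt
Reagents that add atoms: none
Why: Buffered fluoride cleaves the tertiary silyl ether while both esters and the allylic alcohols are stable, which should give the target.

**Compound list**

1 | (S)-4-benzyl-1,3-oxazolidin-2-one | O=C1N[C@@H](Cc2ccccc2)CO1 | starting material
2 | methyl (E)-4-chloro-4-oxobut-2-enoate | COC(=O)/C=C/C(Cl)=O | starting material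
3 | methyl (E)-4-[(4S)-4-benzyl-2-oxo-1,3-oxazolidin-3-yl]-4-oxobut-2-enoate | COC(=O)/C=C/C(=O)N1[C@@H](Cc2ccccc2)COC1=O | intermediate
4 | 4-methylpenta-1,3-diene | C=CC=C(C)C | starting material
5 | methyl (1S,6R)-6-{[(4S)-4-benzyl-2-oxo-1,3-oxazolidin-3-yl]carbonyl}-5,5-dimethylcyclohex-3-ene-1-carboxylate | COC(=O)[C@H]1CC=CC(C)(C)[C@@H]1C(=O)N2[C@@H](Cc3ccccc3)COC2=O | intermediate
6 | methyl (1S,6R)-6-(hydroxymethyl)-5,5-dimethylcyclohex-3-ene-1-carboxylate | COC(=O)[C@H]1CC=CC(C)(C)[C@@H]1CO | intermediate
7 | (3aR,7aR)-4,4-dimethyl-3a,4,7,7a-tetrahydro-2-benzofuran-1(3H)-one | O=C1OC[C@H]2C(C)(C)C=CC[C@@H]12 | intermediate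
8 | (3aR,5S,6R,7aR)-5,6-dihydroxy-4,4-dimethylhexahydro-2-benzofuran-1(3H)-one | O=C1OC[C@H]2C(C)(C)[C@H](O)[C@H](O)C[C@@H]12 | intermediate
9 | (3aR,5S,6R,7aR)-5,6-(isopropylidenedioxy)-4,4-dimethylhexahydro-2-benzofuran-1(3H)-one | O=C1OC[C@H]2C(C)(C)[C@@H]3OC(C)(C)O[C@@H]3C[C@@H]12 | intermediate
10 | (R)-(−)-linalool | C=C[C@](C)(O)CCC=C(C)C | starting material
11 | (3R)-3-[(tert-butyldimethylsilyl)oxy]-3,7-dimethylocta-1,6-diene | C=C[C@](C)(O[Si](C)(C)C(C)(C)C)CCC=C(C)C | intermediate
12 | (2E,6R)-6-[(tert-butyldimethylsilyl)oxy]-2,6-dimethylocta-2,7-dien-1-ol | C=C[C@](C)(O[Si](C)(C)C(C)(C)C)CC/C=C(\C)CO | intermediate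
13 | O-ethyl lactonium (dialkoxycarbenium) tetrafluoroborate of 9 | CC[O+]=C1OC[C@H]2C(C)(C)[C@@H]3OC(C)(C)O[C@@H]3C[C@@H]12.F[B-](F)(F)F | intermediate
14 | mixed cyclic orthoester of 9 (C20 bearing OEt and the allyloxy group of 12; C20 epimers) | CCOC1(OC/C(C)=C/CC[C@](C)(C=C)O[Si](C)(C)C(C)(C)C)OC[C@H]2C(C)(C)[C@@H]3OC(C)(C)O[C@@H]3C[C@@H]12 | intermediate
15 | cyclic ketene acetal C10=C20(O-allyl)–O–C6 | C=C[C@](C)(O[Si](C)(C)C(C)(C)C)CC/C=C(\C)COC1=C2C[C@H]3OC(C)(C)O[C@H]3C(C)(C)[C@@H]2CO1 | intermediate
16 | (13R)-13-[(tert-butyldimethylsilyl)oxy]-2α,3α-(isopropylidenedioxy)-6,7-seco-labda-7,14-dien-20,6-olide | C=C[C@](C)(O[Si](C)(C)C(C)(C)C)CC[C@@H](C(C)=C)[C@]12C(=O)OC[C@H]1C(C)(C)[C@@H]3OC(C)(C)O[C@@H]3C2 | intermediate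
17 | (13R)-13-[(tert-butyldimethylsilyl)oxy]-2α,3α-(isopropylidenedioxy)-6,7-seco-labda-7,14-diene-6,20-diol | C=C[C@](C)(O[Si](C)(C)C(C)(C)C)CC[C@@H](C(C)=C)[C@@]1(CO)C[C@H]2OC(C)(C)O[C@H]2C(C)(C)[C@@H]1CO | intermediate
18 | 6-O-triethylsilyl ether of 17 | C=C[C@](C)(O[Si](C)(C)C(C)(C)C)CC[C@@H](C(C)=C)[C@@]1(CO)C[C@H]2OC(C)(C)O[C@H]2C(C)(C)[C@@H]1CO[Si](CC)(CC)CC | intermediate
19 | 20-acetate of 18 | C=C[C@](C)(O[Si](C)(C)C(C)(C)C)CC[C@@H](C(C)=C)[C@@]1(COC(C)=O)C[C@H]2OC(C)(C)O[C@H]2C(C)(C)[C@@H]1CO[Si](CC)(CC)CC | intermediate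
20 | (13R)-20-acetoxy-13-[(tert-butyldimethylsilyl)oxy]-2α,3α-(isopropylidenedioxy)-6,7-seco-labda-7,14-dien-6-al | C=C[C@](C)(O[Si](C)(C)C(C)(C)C)CC[C@@H](C(C)=C)[C@@]1(COC(C)=O)C[C@H]2OC(C)(C)O[C@H]2C(C)(C)[C@@H]1C=O | intermediate
21 | (13R)-20-acetoxy-13-[(tert-butyldimethylsilyl)oxy]-2α,3α-(isopropylidenedioxy)labda-8(17),14-dien-6β-ol | C=C[C@](C)(O[Si](C)(C)C(C)(C)C)CC[C@H]1C(=C)C[C@@H](O)[C@H]2C(C)(C)[C@@H]3OC(C)(C)O[C@@H]3C[C@]12COC(C)=O | intermediate
22 | 6-O-(1H-imidazol-1-ylcarbonothioyl) derivative of 21 | C=C[C@](C)(O[Si](C)(C)C(C)(C)C)CC[C@H]1C(=C)C[C@@H](OC(=S)n4ccnc4)[C@H]2C(C)(C)[C@@H]3OC(C)(C)O[C@@H]3C[C@]12COC(C)=O | intermediate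
23 | (13R)-20-acetoxy-13-[(tert-butyldimethylsilyl)oxy]-2α,3α-(isopropylidenedioxy)labda-8(17),14-diene | C=C[C@](C)(O[Si](C)(C)C(C)(C)C)CC[C@H]1C(=C)CC[C@H]2C(C)(C)[C@@H]3OC(C)(C)O[C@@H]3C[C@]12COC(C)=O | intermediate
24 | (13R)-20-acetoxy-13-[(tert-butyldimethylsilyl)oxy]labda-8(17),14-diene-2α,3α-diol | C=C[C@](C)(O[Si](C)(C)C(C)(C)C)CC[C@H]1C(=C)CC[C@H]2C(C)(C)[C@H](O)[C@H](O)C[C@]12COC(C)=O | intermediate
25 | angelic acid, (Z)-2-methylbut-2-enoic acid | OC(=O)/C(C)=C\C | starting material
26 | angelic 2,4,6-trichlorobenzoic anhydride | O=C(OC(=O)/C(C)=C\C)c1c(Cl)cc(Cl)cc1Cl | intermediate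
27 | (13R)-20-acetoxy-2α-angeloyloxy-13-[(tert-butyldimethylsilyl)oxy]labda-8(17),14-dien-3α-ol | C=C[C@](C)(O[Si](C)(C)C(C)(C)C)CC[C@H]1C(=C)CC[C@H]2C(C)(C)[C@H](O)[C@H](OC(=O)/C(C)=C\C)C[C@]12COC(C)=O | intermediate
28 | (13R)-20-acetoxy-2α-angeloyloxy-13-[(tert-butyldimethylsilyl)oxy]labda-8(17),14-diene-3α,7α-diol | C=C[C@](C)(O[Si](C)(C)C(C)(C)C)CC[C@H]1C(=C)[C@H](O)C[C@H]2C(C)(C)[C@H](O)[C@H](OC(=O)/C(C)=C\C)C[C@]12COC(C)=O | intermediate
29 | (13R)-20-acetoxy-2α-angeloyloxylabda-8(17),14-diene-3α,7α,13-triol (CNP0251485.1) | C=C[C@](C)(O)CC[C@H]1C(=C)[C@H](O)C[C@H]2C(C)(C)[C@H](O)[C@H](OC(=O)/C(C)=C\C)C[C@]12COC(C)=O | target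

**Step count and risks**

Total step count: 20. Longest linear sequence: 18 steps (steps 1–5 and 8–20, from 1 and 2 to 29); the linalool branch (steps 6–7) joins at step 8.

The three steps most likely to fail:

Step 2 (Diels–Alder reaction). The Z-methyl group of the diene disfavours its s-cis conformer, so Lewis-acid-induced cationic oligomerisation of the diene may outrun cycloaddition, and a stepwise bond formation could erode regio- and facial control. The fallback sets out from 4 and comes back at 7. Diene 4 is heated with maleic anhydride (toluene, 110 °C, trace of hydroquinone) without any Lewis acid to give the racemic cis-anhydride F1. NaBH4 in THF at 0 °C should attack the carbonyl next to the more substituted carbon (C6, beside the gem-dimethyl group), giving the racemic cis-lactone F2. AlMe3-mediated aminolysis with (S)-1-phenylethylamine gives two diastereomeric hydroxy amides, from which the hydroxy amide F3 with the ring configuration of 7 is separated by crystallisation or chromatography. TsOH in hot toluene relactonises it to 7 and returns the amine.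

Step 9 (Johnson–Claisen rearrangement). At 140 °C the orthoester may lose the allylic alcohol instead of ethanol or open to an acyclic ketene acetal of undefined geometry, and a boat transition state may compete, so the rearrangement may stall or the C9 configuration may be eroded; the oxonium salt of step 8 may also attack the acetonide. The fallback sets out from 9 (with 12) and comes back at 16. Saponification of 9 (KOH, MeOH/H2O) and silylation of the salt with TBSCl/imidazole gives the silyl ester silyl ether F4, whose silyl ester is cleaved by K2CO3 in aqueous MeOH to the 6-O-TBS acid F5. Esterification with 12 (EDC·HCl, DMAP) gives the allyl ester F6. Ireland–Claisen rearrangement (KN(SiMe3)2, Me3SiCl, toluene, −78 → 80 °C, base and solvent being the handles on ketene acetal geometry) gives the quaternary acid F7, with the new bond formed anti to the C5 substituent. HF·pyridine removes the primary silyl ether to give the hydroxy acid F8, which closes to 16 with TsOH (cat.).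

Step 19 (allylic hydroxylation). The new allylic alcohol may be over-oxidised to the enone, oxidation may compete at C9 or at the angelate methyl groups, and facial selectivity at C7 may be incomplete. The fallback sets out from 27 and comes back at 28, running the same ene/[2,3] logic stepwise. Ca(OCl)2/CO2 (CH2Cl2/H2O, 0 °C) ene-chlorinates only the nucleophilic C8=C17 alkene, taking hydrogen from the C7 methylene, to give the allylic chloride F9. NaSePh (from PhSeSePh/NaBH4, EtOH, 0 °C) displaces the primary allylic chloride to give the allylic selenide F10. H2O2/pyridine oxidises selenium, and the [2,3]-sigmatropic shift of the selenoxide delivers oxygen to the α face of C7; hydrolysis of the selenenate gives 28.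

Further compounds
F1 | step 2 | racemic cis-4,4-dimethyl-3a,4,7,7a-tetrahydro-2-benzofuran-1,3-dione (relative configuration shown) | O=C1OC(=O)[C@H]2C(C)(C)C=CC[C@@H]12
F2 | step 2 | racemic cis-4,4-dimethyl-3a,4,7,7a-tetrahydro-2-benzofuran-1(3H)-one (racemate of 7; relative configuration shown) | O=C1OC[C@H]2C(C)(C)C=CC[C@@H]12
F3 | step 2 | (1R,6R)-6-(hydroxymethyl)-5,5-dimethyl-N-[(1S)-1-phenylethyl]cyclohex-3-ene-1-carboxamide | C[C@H](NC(=O)[C@@H]1CC=CC(C)(C)[C@@H]1CO)c1ccccc1
F4 | step 9 | tert-butyldimethylsilyl ester of the 6-O-TBS seco acid of 9 | CC(C)(C)[Si](C)(C)OC(=O)[C@@H]1C[C@H]2OC(C)(C)O[C@H]2C(C)(C)[C@@H]1CO[Si](C)(C)C(C)(C)C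
F5 | step 9 | 6-O-TBS seco acid of 9 (C20 carboxylic acid; 5α-H and 10α-H) | OC(=O)[C@@H]1C[C@H]2OC(C)(C)O[C@H]2C(C)(C)[C@@H]1CO[Si](C)(C)C(C)(C)C
F6 | step 9 | ester of F5 with allylic alcohol 12 | C=C[C@](C)(O[Si](C)(C)C(C)(C)C)CC/C=C(\C)COC(=O)[C@@H]1C[C@H]2OC(C)(C)O[C@H]2C(C)(C)[C@@H]1CO[Si](C)(C)C(C)(C)C
F7 | step 9 | (13R)-6,13-bis[(tert-butyldimethylsilyl)oxy]-2α,3α-(isopropylidenedioxy)-6,7-seco-labda-7,14-dien-20-oic acid | C=C[C@](C)(O[Si](C)(C)C(C)(C)C)CC[C@@H](C(C)=C)[C@@]1(C(=O)O)C[C@H]2OC(C)(C)O[C@H]2C(C)(C)[C@@H]1CO[Si](C)(C)C(C)(C)C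
F8 | step 9 | (13R)-13-[(tert-butyldimethylsilyl)oxy]-6-hydroxy-2α,3α-(isopropylidenedioxy)-6,7-seco-labda-7,14-dien-20-oic acid | C=C[C@](C)(O[Si](C)(C)C(C)(C)C)CC[C@@H](C(C)=C)[C@@]1(C(=O)O)C[C@H]2OC(C)(C)O[C@H]2C(C)(C)[C@@H]1CO
F9 | step 19 | (13R)-20-acetoxy-2α-angeloyloxy-13-[(tert-butyldimethylsilyl)oxy]-17-chlorolabda-7,14-dien-3α-ol | C=C[C@](C)(O[Si](C)(C)C(C)(C)C)CC[C@H]1C(CCl)=CC[C@H]2C(C)(C)[C@H](O)[C@H](OC(=O)/C(C)=C\C)C[C@]12COC(C)=O
F10 | step 19 | (13R)-20-acetoxy-2α-angeloyloxy-13-[(tert-butyldimethylsilyl)oxy]-17-(phenylselanyl)labda-7,14-dien-3α-ol | C=C[C@](C)(O[Si](C)(C)C(C)(C)C)CC[C@H]1C(C[Se]c3ccccc3)=CC[C@H]2C(C)(C)[C@H](O)[C@H](OC(=O)/C(C)=C\C)C[C@]12COC(C)=O
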